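# Proposed synthesis of (2R)-2,5,7,8-tetramethyl-2-[(4R,8S)-4,8,12-trimethyltridec-12-en-1-yl]chroman-6-ol (23)

## Analysis of the target

The target 23 is a 6-chromanol: a fully substituted benzene ring (C4a, C5, C6, C7, C8, C8a; methyls on C5, C7 and C8, free hydroxyl on C6) fused to a dihydropyran ring (O1, C2, C3, C4, C4a, C8a). C2 carries a methyl group and a chain C1' to C13' with methyl branches on C4', C8' and C12' and a 1,1-disubstituted alkene C12'=C13'. There are three stereocentres: C2 (R), C4' (R) and C8', which has the same spatial sense as in natural α-tocopherol but the descriptor S, because the arm ending in the isopropenyl group outranks the arm leading to the ring. Each centre is separated from the next by three methylene groups, so none can direct another, and a wrong epimer would be a remote diastereomer that ordinary chromatography will not remove. The sensitive groups are the electron-rich phenol, which oxidises easily (most readily as the phenoxide), and the terminal alkene, which cannot pass through a hydrogenation and moves into the chain under acid. The hard part is C2, a fully substituted ether carbon whose two carbon substituents (methyl and a methylene chain) differ little in size, attached to a chain without functional handles. The plan rests on the position of C2 next to O1 and two atoms from C4. If C4 is carried as a carbonyl, O-silylation turns the ring O1–C2–C3–C4–C4a–C8a into an aromatic benzopyrylium whose electrophilic carbon is C2. The bond C2–C1' and the C2 configuration can then be made in one catalytic step, with C1'≡C2' of an alkyne as the nucleophile.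

## Retrosynthetic reasoning

23 to 22. The last operation is cleavage of the O6–Si bond. The phenol is kept as its silyl ether 22 throughout, because the free phenol would be oxidised and would consume the organometallic reagents.

22 to 20 and 21. The bond C11'–C12' is cut. The isopropenyl group has to come in after every reductive step, and this cut leaves a primary sulfonate at C11' (20) and the alkenyl Grignard reagent 21. No stereocentre lies at either carbon.

20 back to 17. The sulfonate 20 comes from the primary alcohol 19. The C4 methylene of 19 comes from the C4 alcohol 18 and this from the C4 ketone 17. The C4 oxygen is put back on purpose: it is the handle that activates C2 in the key step, and its removal costs two simple reductions.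

17 to 16. The saturated C1'–C2' unit of 17 is traced back to the alkyne of 16 and the C11' hydroxyl to a benzyl ether. One hydrogenation should do both in the forward direction.

16 to 5 and 13 (key disconnection). The bond C2–C1' is cut. It is the only bond whose formation creates the quaternary stereocentre and joins two fragments of similar size in the same step. Cutting O1–C2 instead would mean closing the ring on a substrate that already carries the chain, or carrying only a stub of it. The forward step has to deliver the acetylide of 13 to C2 of the benzopyrylium 14 (made from 5) on one face, and a linear alkyne is the slimmest carbon nucleophile for a centre this crowded.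

5 to 1. The silyl ether 5 comes from the hydroxychromone 4. The pyranone of 4 is opened at O1–C2 and C2–C3 to the diketone 3, which is the Claisen product of the acetophenone 2. The acetyl group of 2 is removed to give 1, whose single free ring carbon fixes the regiochemistry.

13 to 9. The bond C2'–C3' is cut (acetylide displacement of the chloride 12). The benzyl ether of 12 comes from the alcohol 11, and the C11' hydroxyl of 11 from ozonolysis (through the aldehyde 10) of the isopropylidene alkene of 9.

9 to 6 and 7. The bond C5'–C6' is cut between two methylene groups, away from both stereocentres. The bromide 6 (through its Grignard reagent 8) supplies C6' to C11' with C8'. The dihalide 7 supplies C3' to C5' with C4'. Its two halogens differ enough in reactivity that no protecting group is needed.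

## Alternatives that were turned down

Alternative 1: The pyran ring is opened at O1–C2 and the chain is cut at C1'–C2', which leads to the alkenyl phenol A2. In the forward step Pd(OCOCF3)2 (divalent palladium) with a chiral bis(oxazolinyl)binaphthyl ligand activates the 1,1-disubstituted alkene, and the phenol oxygen adds to its inner carbon in a 6-exo oxypalladation that creates C2. The primary alkylpalladium on C1' has no β-hydrogen, so it inserts carbon monoxide and is released by methanol as the ester A1, while p-benzoquinone returns the metal to the divalent state. In its favour, ring and quaternary centre arise together from an achiral phenol, and C3 and C4 are methylenes from the start. On that point it is stronger than the chosen plan, which spends two steps on removing the C4 oxygen. Against it, A1 holds only two of the thirteen chain carbons. The other eleven, with C4' and C8', would still have to be joined by reduction, olefination and hydrogenation, and the isopropenyl end would again have to be added after that. The ligand has to be made in several steps. The 6-O-methyl ether would have to be cleaved at the end with a Lewis acid beside the acid-sensitive alkene, or by oxidation to the quinone and reductive re-closure. The chosen alkynylation attaches C1' to C11' in the same bond that sets C2, and its phenol protecting group leaves with fluoride.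

Alternative 2: The chain is cut in the middle, at C6'–C7', far from every stereocentre. The two N-hydroxyphthalimide esters A3 (chroman half with C2 and C4') and A4 (half with C8' and the isopropenyl group) would be reduced at a cathode with NiCl2·6H2O and 2,2':6',2''-terpyridine. Each loses CO2 to a primary alkyl radical and nickel joins the two to the acetate A5. In its favour, both acids are close to chiral-pool terpenoid acids, the alkene is brought in intact, and only deacetylation follows. In steps after the key bond it is clearly stronger than the chosen route (one against six). Against it, the two radicals are both unhindered primary alkyls, so the metal cannot tell them apart and the cross product competes with both homodimers. The chroman half is the costly one, and the three products are all lipophilic and hard to separate. Most important, A3 already contains the quaternary C2, so the real problem is only moved into the synthesis of A3. The chosen plan forms the bond that solves C2, between partners of opposite polarity, so that only the cross product can form.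

Alternative 3: No skeletal bond is cut. C4' and C8' are traced back to the E-trisubstituted alkenes C3'=C4' and C7'=C8' of the dienyl ketone A6. In the forward step [Ir(cod)(L)]B(C6H3(CF3)2)4 (monovalent iridium, L a chiral pyridyl phosphinite) would add hydrogen to both alkenes under catalyst control to give A7, and the C12' ketone would then be methylenated. In its favour, two stereocentres come from one catalytic step. A methyl ketone is also a very good precursor of the 1,1-disubstituted alkene, arguably better than the sulfonate coupling used here, so in stereo-economy of the chain it is the stronger plan. Against it, A6 must be geometrically pure at both alkenes, since each Z isomer would end as an inseparable epimer. A6 already needs C2 and a long linear chain assembly. The aryl acetate would not survive a phosphorus ylide, so a protecting-group exchange would precede the olefination. The chosen plan takes C4' and C8' enantiopure from the chiral pool and spends its one asymmetric catalytic step on C2, the only centre that cannot be bought.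

Key step: step 8

## Remarks on the chemistry (assumptions)

- The sense of induction of the bis(oxazoline) ligand on this benzopyrylium is found in the first run, and the ligand enantiomer for step 8 is chosen to deliver (2S)-16.
- Compounds 6 and 7 are taken as purchasable. Each is otherwise one Appel halogenation away from the commercial alcohol ((R)-citronellol and (S)-3-bromo-2-methylpropan-1-ol).

## Route

Step 1
Reactants: 1 trimethylhydroquinone (2,3,5-trimethylbenzene-1,4-diol)
Product: 2 1-(2,5-dihydroxy-3,4,6-trimethylphenyl)ethan-1-one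
Conditions: AcOH, BF3·OEt2 (3 equiv), 100 °C, argon; then H2O
Reagents that add atoms: acetic acid, CC(=O)O
Why: Friedel–Crafts C-acetylation (equivalent to O-acetylation and Fries rearrangement under BF3); the ring has one unsubstituted carbon, ortho to a hydroxyl, so only one regioisomer can form, and the product is held as its boron chelate until hydrolysis.

Step 2
Reactants: 2 1-(2,5-dihydroxy-3,4,6-trimethylphenyl)ethan-1-one
Product: 4 6-hydroxy-2,5,7,8-tetramethyl-4H-chromen-4-one, via diketone 3 (not isolated)
Conditions: NaH (5 equiv), EtOAc (6 equiv), THF, 0 °C to reflux, argon; then conc. HCl, AcOH, 90 °C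
Reagents that add atoms: ethyl acetate, CCOC(C)=O
Why: Claisen condensation of the methyl ketone enolate (formed after both phenols are deprotonated) with the ester gives the 1,3-diketone 3; acid then closes the pyranone by attack of the ortho hydroxyl on the outer carbonyl and loss of water, the classical 2-methylchromone synthesis.

Step 3
Reactants: 4 6-hydroxy-2,5,7,8-tetramethyl-4H-chromen-4-one
Product: 5 6-[(tert-butyldimethylsilyl)oxy]-2,5,7,8-tetramethyl-4H-chromen-4-one
Conditions: TBSCl (1.5 equiv), imidazole (3 equiv), DMF, 50 °C
Reagents that add atoms: tert-butyldimethylsilyl chloride, CC(C)(C)[Si](C)(C)Cl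
Why: Silylation of the phenol; the hydroxyl lies between two methyl groups, hence the gentle heating, and the silyl chloride does not touch the chromone carbonyl.

Step 4
Reactants: 6 (R)-citronellyl bromide [(6R)-8-bromo-2,6-dimethyloct-2-ene]; 7 (S)-1-bromo-3-chloro-2-methylpropane
Product: 9 (6S,10R)-11-chloro-2,6,10-trimethylundec-2-ene, via Grignard reagent 8 (not isolated)
Conditions: Mg, THF, 40 °C; then 7 (1.2 equiv), Li2CuCl4 (3 mol %), NMP (4 equiv), THF, 0 to 20 °C
Reagents that add atoms: none
Why: Grignard formation followed by copper-catalysed sp3–sp3 cross-coupling (Li2CuCl4 is reduced in the flask to the active monovalent copper species); the C–Br bond of 7 couples and the C–Cl bond does not under these conditions, and neither stereocentre is a reacting carbon, so both are carried over unchanged (the descriptors change only through priority).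

Step 5
Reactants: 9 (6S,10R)-11-chloro-2,6,10-trimethylundec-2-ene
Product: 11 (4S,8R)-9-chloro-4,8-dimethylnonan-1-ol, via chloro aldehyde 10 (not isolated)
Conditions: O3, CH2Cl2/MeOH, −78 °C; then NaBH4, −78 to 20 °C
Reagents that add atoms: ozone, [O-][O+]=O
Why: Ozonolysis of the electron-rich trisubstituted alkene with borohydride work-up gives the primary alcohol at the future C11'; the alkyl chloride is inert to ozone and to NaBH4.

Step 6
Reactants: 11 (4S,8R)-9-chloro-4,8-dimethylnonan-1-ol
Product: 12 ({[(4S,8R)-9-chloro-4,8-dimethylnonyl]oxy}methyl)benzene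
Conditions: NaH (1.3 equiv), BnBr (1.2 equiv), Bu4NI (5 mol %), THF, 0 to 20 °C
Reagents that add atoms: benzyl bromide, BrCc1ccccc1
Why: Williamson etherification; benzyl bromide reacts with the alkoxide far faster than the β-branched primary chloride, so displacement of chloride should not compete.

Step 7
Reactants: 12 ({[(4S,8R)-9-chloro-4,8-dimethylnonyl]oxy}methyl)benzene
Product: 13 ({[(4S,8R)-4,8-dimethylundec-10-yn-1-yl]oxy}methyl)benzene [(4R,8S)-11-(benzyloxy)-4,8-dimethylundec-1-yne]
Conditions: LiC≡CH·H2NCH2CH2NH2 (3 equiv), NaI (0.2 equiv), DMSO, 20 to 45 °C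
Reagents that add atoms: lithium acetylide–ethylenediamine complex, [Li+].[C-]#C.NCCN
Why: SN2 displacement by acetylide in DMSO, helped by iodide (Finkelstein exchange in the flask); substitution is at the CH2 group, so the neighbouring stereocentre is untouched, and the product is protected from alkyne migration as its lithium salt until work-up.

Step 8
Reactants: 5 6-[(tert-butyldimethylsilyl)oxy]-2,5,7,8-tetramethyl-4H-chromen-4-one; 13 ({[(4S,8R)-4,8-dimethylundec-10-yn-1-yl]oxy}methyl)benzene
Product: 16 (2S)-2-[(4R,8S)-11-(benzyloxy)-4,8-dimethylundec-1-yn-1-yl]-6-[(tert-butyldimethylsilyl)oxy]-2,5,7,8-tetramethylchroman-4-one, via benzopyrylium triflate 14 (not isolated), via silyl enol ether 15 (not isolated)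
Conditions: 5 (1.3 equiv), TBSOTf (1.3 equiv), PhMe, 60 °C; then added to 13 (1.0 equiv), CuI (10 mol %), chiral 2,2'-(propane-2,2-diyl)bis(4-phenyl-4,5-dihydro-1,3-oxazole) (12 mol %, the enantiomer that gives (2S)-16), iPr2NEt (1.6 equiv), PhMe, −40 °C; then 2 M aq. HCl, THF, 0 °C
Reagents that add atoms: none
Why: O-Silylation of the carbonyl of 5 gives the aromatic 4-silyloxybenzopyrylium 14, whose electrophilic carbon next to O1 is C2, while iPr2NEt deprotonates 13 at the ligand-bound monovalent copper centre to give a chiral copper acetylide. The acetylide carbon C1' bonds to C2 of 14 to give the silyl enol ether 15, and dilute acid then hydrolyses the enol ether, but not the hindered aryl ether, to the chromanone 16. The closest known reaction type is the copper bis(oxazoline)-catalysed alkynylation of 2-alkyl-4-silyloxybenzopyrylium triflates to chromanones with a tertiary ether carbon, applied here to a more electron-rich trimethylated cation and an aliphatic alkyne. No ring is closed and one skeletal bond, C2–C1', is formed. The new stereocentre C2 is set by the catalyst alone: the cation is planar and C4' and C8' of the acetylide are too remote to bias the approach, so the ligand enantiomer decides the face (the descriptor of 16 is S only because the alkynyl group outranks C3; the arrangement is that of 23). Attack at C2 and not at C4 is secured by the substrate, since C4 carries the silyloxy donor and is shielded by the methyl on C5, whereas C2 is flanked only by a methyl and O1. The benzyl ether and the aryl silyl ether are inert to the silyl triflate and the amine at this temperature, and deprotonation of the C2 methyl of 14 by the amine is reversible and should only lower the concentration of the electrophile.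

Step 9
Reactants: 16 (2S)-2-[(4R,8S)-11-(benzyloxy)-4,8-dimethylundec-1-yn-1-yl]-6-[(tert-butyldimethylsilyl)oxy]-2,5,7,8-tetramethylchroman-4-one
Product: 17 (2R)-6-[(tert-butyldimethylsilyl)oxy]-2-[(4R,8S)-11-hydroxy-4,8-dimethylundecyl]-2,5,7,8-tetramethylchroman-4-one
Conditions: H2 (1 atm), 10% Pd/C, EtOAc/EtOH, 20 °C
Reagents that add atoms: none
Why: Heterogeneous hydrogenation saturates the alkyne and cleaves the benzyl ether by hydrogenolysis in one operation; the hindered aryl ketone and the aryl silyl ether should not react in neutral medium at this pressure, and neutral conditions avoid base-induced opening of the β-aryloxy ketone, which would erode C2.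

Step 10
Reactants: 17 (2R)-6-[(tert-butyldimethylsilyl)oxy]-2-[(4R,8S)-11-hydroxy-4,8-dimethylundecyl]-2,5,7,8-tetramethylchroman-4-one
Product: 18 (2R)-6-[(tert-butyldimethylsilyl)oxy]-2-[(4R,8S)-11-hydroxy-4,8-dimethylundecyl]-2,5,7,8-tetramethylchroman-4-ol (both C4 epimers)
Conditions: NaBH4 (2 equiv), MeOH/THF, 0 to 20 °C
Reagents that add atoms: none
Why: Borohydride reduction of the aryl ketone; the configuration at C4 does not matter because C4 becomes a methylene in the next step, and the low temperature keeps ring opening of the ketone from competing.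

Step 11
Reactants: 18 (2R)-6-[(tert-butyldimethylsilyl)oxy]-2-[(4R,8S)-11-hydroxy-4,8-dimethylundecyl]-2,5,7,8-tetramethylchroman-4-ol
Product: 19 (4S,8R)-11-[(2R)-6-[(tert-butyldimethylsilyl)oxy]-2,5,7,8-tetramethylchroman-2-yl]-4,8-dimethylundecan-1-ol
Conditions: Et3SiH (3 equiv), CF3CO2H (10 equiv), CH2Cl2, 0 °C; then sat. aq. NaHCO3, MeOH, 20 °C
Reagents that add atoms: none
Why: Ionic hydrogenation: acid ionises the benzylic C4 alcohol to a cation stabilised by O1 through C8a, and the silane delivers hydride; the primary alcohol cannot ionise, and any trifluoroacetate formed on it is cleaved in the bicarbonate/methanol work-up.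

Step 12
Reactants: 19 (4S,8R)-11-[(2R)-6-[(tert-butyldimethylsilyl)oxy]-2,5,7,8-tetramethylchroman-2-yl]-4,8-dimethylundecan-1-ol
Product: 20 (4S,8R)-11-[(2R)-6-[(tert-butyldimethylsilyl)oxy]-2,5,7,8-tetramethylchroman-2-yl]-4,8-dimethylundecyl 4-methylbenzenesulfonate
Conditions: TsCl (1.3 equiv), pyridine, DMAP (5 mol %), CH2Cl2, 0 to 20 °C
Reagents that add atoms: 4-methylbenzenesulfonyl chloride, Cc1ccc(cc1)S(Cl)(=O)=O
Why: Sulfonylation of the only free hydroxyl, a primary alcohol.

Step 13
Reactants: 20 (4S,8R)-11-[(2R)-6-[(tert-butyldimethylsilyl)oxy]-2,5,7,8-tetramethylchroman-2-yl]-4,8-dimethylundecyl 4-methylbenzenesulfonate; 21 isopropenylmagnesium bromide (prop-1-en-2-ylmagnesium bromide)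
Product: 22 tert-butyldimethyl({(2R)-2,5,7,8-tetramethyl-2-[(4R,8S)-4,8,12-trimethyltridec-12-en-1-yl]chroman-6-yl}oxy)silane
Conditions: 21 (3 equiv), Li2CuCl4 (5 mol %), THF, −78 to 20 °C
Reagents that add atoms: none
Why: Copper-catalysed coupling of an alkenyl Grignard reagent with a primary alkyl sulfonate forms C11'–C12' and brings in the 1,1-disubstituted alkene after all reductions are over; the hindered aryl silyl ether is inert to the Grignard reagent.

Step 14
Reactants: 22 tert-butyldimethyl({(2R)-2,5,7,8-tetramethyl-2-[(4R,8S)-4,8,12-trimethyltridec-12-en-1-yl]chroman-6-yl}oxy)silane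
Product: 23 (2R)-2,5,7,8-tetramethyl-2-[(4R,8S)-4,8,12-trimethyltridec-12-en-1-yl]chroman-6-ol
Conditions: Bu4NF (1.2 equiv), AcOH (1.2 equiv), THF, 0 °C, argon
Reagents that add atoms: none
Why: Fluoride cleaves the aryl silyl ether; the acetic acid buffer and the exclusion of air keep the phenoxide from oxidising and the alkene from migrating.

## Compound list

1 | trimethylhydroquinone (2,3,5-trimethylbenzene-1,4-diol) | Cc1cc(O)c(C)c(C)c1O | starting material
2 | 1-(2,5-dihydroxy-3,4,6-trimethylphenyl)ethan-1-one | CC(=O)c1c(O)c(C)c(C)c(O)c1C | intermediate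
3 | 1-(2,5-dihydroxy-3,4,6-trimethylphenyl)butane-1,3-dione (formed in the flask) | CC(=O)CC(=O)c1c(O)c(C)c(C)c(O)c1C | intermediate
4 | 6-hydroxy-2,5,7,8-tetramethyl-4H-chromen-4-one | CC1=CC(=O)c2c(C)c(O)c(C)c(C)c2O1 | intermediate
5 | 6-[(tert-butyldimethylsilyl)oxy]-2,5,7,8-tetramethyl-4H-chromen-4-one | CC1=CC(=O)c2c(C)c(O[Si](C)(C)C(C)(C)C)c(C)c(C)c2O1 | intermediate
6 | (R)-citronellyl bromide, (6R)-8-bromo-2,6-dimethyloct-2-ene | CC(C)=CCC[C@@H](C)CCBr | starting material
7 | (S)-1-bromo-3-chloro-2-methylpropane | BrC[C@@H](C)CCl | starting material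
8 | [(3R)-3,7-dimethyloct-6-en-1-yl]magnesium bromide (formed in the flask) | CC(C)=CCC[C@@H](C)CC[Mg]Br | intermediate
9 | (6S,10R)-11-chloro-2,6,10-trimethylundec-2-ene | CC(C)=CCC[C@@H](C)CCC[C@@H](C)CCl | intermediate
10 | (4S,8R)-9-chloro-4,8-dimethylnonanal (formed in the flask) | O=CCC[C@@H](C)CCC[C@@H](C)CCl | intermediate
11 | (4S,8R)-9-chloro-4,8-dimethylnonan-1-ol | OCCC[C@@H](C)CCC[C@@H](C)CCl | intermediate
12 | ({[(4S,8R)-9-chloro-4,8-dimethylnonyl]oxy}methyl)benzene | c1ccccc1COCCC[C@@H](C)CCC[C@@H](C)CCl | intermediate
13 | ({[(4S,8R)-4,8-dimethylundec-10-yn-1-yl]oxy}methyl)benzene | c1ccccc1COCCC[C@@H](C)CCC[C@@H](C)CC#C | intermediate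
14 | 4,6-bis[(tert-butyldimethylsilyl)oxy]-2,5,7,8-tetramethylchromenylium trifluoromethanesulfonate (formed in the flask) | Cc1cc(O[Si](C)(C)C(C)(C)C)c2c(C)c(O[Si](C)(C)C(C)(C)C)c(C)c(C)c2[o+]1.[O-]S(=O)(=O)C(F)(F)F | intermediate
15 | (2S)-2-[(4R,8S)-11-(benzyloxy)-4,8-dimethylundec-1-yn-1-yl]-4,6-bis[(tert-butyldimethylsilyl)oxy]-2,5,7,8-tetramethyl-2H-chromene (formed in the flask) | c1ccccc1COCCC[C@@H](C)CCC[C@@H](C)CC#C[C@]1(C)C=C(O[Si](C)(C)C(C)(C)C)c2c(C)c(O[Si](C)(C)C(C)(C)C)c(C)c(C)c2O1 | intermediate
16 | (2S)-2-[(4R,8S)-11-(benzyloxy)-4,8-dimethylundec-1-yn-1-yl]-6-[(tert-butyldimethylsilyl)oxy]-2,5,7,8-tetramethylchroman-4-one | c1ccccc1COCCC[C@@H](C)CCC[C@@H](C)CC#C[C@]1(C)CC(=O)c2c(C)c(O[Si](C)(C)C(C)(C)C)c(C)c(C)c2O1 | intermediate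
17 | (2R)-6-[(tert-butyldimethylsilyl)oxy]-2-[(4R,8S)-11-hydroxy-4,8-dimethylundecyl]-2,5,7,8-tetramethylchroman-4-one | OCCC[C@@H](C)CCC[C@@H](C)CCC[C@]1(C)CC(=O)c2c(C)c(O[Si](C)(C)C(C)(C)C)c(C)c(C)c2O1 | intermediate
18 | (2R)-6-[(tert-butyldimethylsilyl)oxy]-2-[(4R,8S)-11-hydroxy-4,8-dimethylundecyl]-2,5,7,8-tetramethylchroman-4-ol (both C4 epimers) | OCCC[C@@H](C)CCC[C@@H](C)CCC[C@]1(C)CC(O)c2c(C)c(O[Si](C)(C)C(C)(C)C)c(C)c(C)c2O1 | intermediate
19 | (4S,8R)-11-[(2R)-6-[(tert-butyldimethylsilyl)oxy]-2,5,7,8-tetramethylchroman-2-yl]-4,8-dimethylundecan-1-ol | OCCC[C@@H](C)CCC[C@@H](C)CCC[C@]1(C)CCc2c(C)c(O[Si](C)(C)C(C)(C)C)c(C)c(C)c2O1 | intermediate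
20 | (4S,8R)-11-[(2R)-6-[(tert-butyldimethylsilyl)oxy]-2,5,7,8-tetramethylchroman-2-yl]-4,8-dimethylundecyl 4-methylbenzenesulfonate | Cc1ccc(cc1)S(=O)(=O)OCCC[C@@H](C)CCC[C@@H](C)CCC[C@]1(C)CCc2c(C)c(O[Si](C)(C)C(C)(C)C)c(C)c(C)c2O1 | intermediate
21 | isopropenylmagnesium bromide | C=C(C)[Mg]Br | starting material
22 | tert-butyldimethyl({(2R)-2,5,7,8-tetramethyl-2-[(4R,8S)-4,8,12-trimethyltridec-12-en-1-yl]chroman-6-yl}oxy)silane | C=C(C)CCC[C@@H](C)CCC[C@@H](C)CCC[C@]1(C)CCc2c(C)c(O[Si](C)(C)C(C)(C)C)c(C)c(C)c2O1 | intermediate
23 | (2R)-2,5,7,8-tetramethyl-2-[(4R,8S)-4,8,12-trimethyltridec-12-en-1-yl]chroman-6-ol | C=C(C)CCC[C@@H](C)CCC[C@@H](C)CCC[C@]1(C)CCc2c(C)c(O)c(C)c(C)c2O1 | target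

## Step count and least certain steps

Total step count: 14. Longest linear sequence: 11 steps (6 to 23 through steps 4 to 14). The chromone branch (steps 1 to 3) joins at step 8.

Step 8 (key step). The most likely failures are slow addition and poor facial selectivity. The acetylide of an aliphatic alkyne is less reactive and less rigid than an arylacetylide, and the cation 14 is electron-rich and crowded. Loss of the electrophile by deprotonation at its C2 methyl group is a further risk. The fallback sets the C2 centre with a compact silylacetylene and joins the chain afterwards by olefin metathesis. It sets out from 5 (and uses 13 for the chain) and returns at 17. The same copper/bis(oxazoline) addition to 14 (ligand enantiomer again chosen for 2S), now with ethynyltrimethylsilane, should give (2S)-6-[(tert-butyldimethylsilyl)oxy]-2,5,7,8-tetramethyl-2-[(trimethylsilyl)ethynyl]chroman-4-one F1. Brief treatment with K2CO3 in MeOH at 0 °C removes the C-silyl group to give (2S)-6-[(tert-butyldimethylsilyl)oxy]-2-ethynyl-2,5,7,8-tetramethylchroman-4-one F2. Semi-hydrogenation (H2, Pd/CaCO3 poisoned with Pb(OAc)2, quinoline) gives (2S)-6-[(tert-butyldimethylsilyl)oxy]-2-ethenyl-2,5,7,8-tetramethylchroman-4-one F3. The same semi-hydrogenation of 13 gives ({[(4S,8R)-4,8-dimethylundec-10-en-1-yl]oxy}methyl)benzene F4. Cross-metathesis of F3 with an excess of F4 (second-generation Hoveyda–Grubbs catalyst, RuCl2(H2IMes)(=CH-C6H4-2-OiPr), CH2Cl2, 40 °C) should give (2S)-2-[(1E,4R,8S)-11-(benzyloxy)-4,8-dimethylundec-1-en-1-yl]-6-[(tert-butyldimethylsilyl)oxy]-2,5,7,8-tetramethylchroman-4-one F5. Hydrogenation of F5 over 10% Pd/C then gives 17.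

Step 9. The C2–O1 bond is propargylic and, after partial reduction, allylic. Palladium may cleave it by hydrogenolysis, which would open the ring and destroy C2. Traces of copper or amine from step 8 may also stop the debenzylation. The fallback separates the two events and avoids a metal while unsaturation is next to C2. It sets out from 16 and returns at 17. Diimide (4-methylbenzenesulfonohydrazide, NaOAc, THF/H2O, 65 °C) saturates the alkyne to (2R)-2-[(4R,8S)-11-(benzyloxy)-4,8-dimethylundecyl]-6-[(tert-butyldimethylsilyl)oxy]-2,5,7,8-tetramethylchroman-4-one F6. Its benzyl ether is then removed over 10% Pd/C under H2, when no allylic C–O bond is left.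

Step 7. Substitution at the β-branched primary chloride may be slow, and elimination to the 1,1-disubstituted alkene may compete. The fallback reverses the polarity at C3' and builds the alkyne by carbonyl homologation. It sets out from 12 and returns at 13. Magnesium in refluxing THF converts 12 into [(2R,6S)-9-(benzyloxy)-2,6-dimethylnonyl]magnesium chloride F7. Formylation with DMF gives (3R,7S)-10-(benzyloxy)-3,7-dimethyldecanal F8. The Ohira–Bestmann reaction (dimethyl (1-diazo-2-oxopropyl)phosphonate, K2CO3, MeOH) converts F8 into 13. F8 is branched at the β-carbon, so there is no epimerisable centre.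

Step 13. Alkenyl Grignard reagents transfer less readily than alkyl ones under copper catalysis, so exchange of the sulfonate for bromide and incomplete coupling are the likely problems. The fallback moves the nucleophile to C11' and uses palladium. It sets out from 20 and returns at 22. NaI in acetone gives tert-butyl({(2R)-2-[(4R,8S)-11-iodo-4,8-dimethylundecyl]-2,5,7,8-tetramethylchroman-6-yl}oxy)dimethylsilane F9. Activated zinc in THF gives the alkylzinc iodide F10. Negishi coupling of F10 with 2-bromopropene (PdCl2(dppf), a divalent palladium precatalyst, THF, 50 °C) gives 22.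

Step 2. The doubly deprotonated hydroquinone is oxidised easily, and O-acetylation or incomplete C-acylation of the hindered ketone enolate may lower conversion. The fallback makes the diketone by an intramolecular acyl shift. It sets out from 2 and returns at 4. Ac2O, pyridine and DMAP give 2-acetyl-3,5,6-trimethyl-1,4-phenylene diacetate F11. KOtBu in THF at 0 °C brings about the Baker–Venkataraman O-to-C acetyl shift to 4-hydroxy-2,3,6-trimethyl-5-(3-oxobutanoyl)phenyl acetate F12. H2SO4 in refluxing MeOH closes the pyranone and removes the remaining acetate to give 4.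

## Further compounds

F1 | step 8 | (2S)-6-[(tert-butyldimethylsilyl)oxy]-2,5,7,8-tetramethyl-2-[(trimethylsilyl)ethynyl]chroman-4-one | C[Si](C)(C)C#C[C@]1(C)CC(=O)c2c(C)c(O[Si](C)(C)C(C)(C)C)c(C)c(C)c2O1
F2 | step 8 | (2S)-6-[(tert-butyldimethylsilyl)oxy]-2-ethynyl-2,5,7,8-tetramethylchroman-4-one | C#C[C@]1(C)CC(=O)c2c(C)c(O[Si](C)(C)C(C)(C)C)c(C)c(C)c2O1
F3 | step 8 | (2S)-6-[(tert-butyldimethylsilyl)oxy]-2-ethenyl-2,5,7,8-tetramethylchroman-4-one | C=C[C@]1(C)CC(=O)c2c(C)c(O[Si](C)(C)C(C)(C)C)c(C)c(C)c2O1
F4 | step 8 | ({[(4S,8R)-4,8-dimethylundec-10-en-1-yl]oxy}methyl)benzene | c1ccccc1COCCC[C@@H](C)CCC[C@@H](C)CC=C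
F5 | step 8 | (2S)-2-[(1E,4R,8S)-11-(benzyloxy)-4,8-dimethylundec-1-en-1-yl]-6-[(tert-butyldimethylsilyl)oxy]-2,5,7,8-tetramethylchroman-4-one | c1ccccc1COCCC[C@@H](C)CCC[C@@H](C)C/C=C/[C@]1(C)CC(=O)c2c(C)c(O[Si](C)(C)C(C)(C)C)c(C)c(C)c2O1
F6 | step 9 | (2R)-2-[(4R,8S)-11-(benzyloxy)-4,8-dimethylundecyl]-6-[(tert-butyldimethylsilyl)oxy]-2,5,7,8-tetramethylchroman-4-one | c1ccccc1COCCC[C@@H](C)CCC[C@@H](C)CCC[C@]1(C)CC(=O)c2c(C)c(O[Si](C)(C)C(C)(C)C)c(C)c(C)c2O1
F7 | step 7 | [(2R,6S)-9-(benzyloxy)-2,6-dimethylnonyl]magnesium chloride | c1ccccc1COCCC[C@@H](C)CCC[C@@H](C)C[Mg]Cl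
F8 | step 7 | (3R,7S)-10-(benzyloxy)-3,7-dimethyldecanal | c1ccccc1COCCC[C@@H](C)CCC[C@@H](C)CC=O
F9 | step 13 | tert-butyl({(2R)-2-[(4R,8S)-11-iodo-4,8-dimethylundecyl]-2,5,7,8-tetramethylchroman-6-yl}oxy)dimethylsilane | ICCC[C@@H](C)CCC[C@@H](C)CCC[C@]1(C)CCc2c(C)c(O[Si](C)(C)C(C)(C)C)c(C)c(C)c2O1
F10 | step 13 | {(4S,8R)-11-[(2R)-6-[(tert-butyldimethylsilyl)oxy]-2,5,7,8-tetramethylchroman-2-yl]-4,8-dimethylundecyl}zinc iodide | I[Zn]CCC[C@@H](C)CCC[C@@H](C)CCC[C@]1(C)CCc2c(C)c(O[Si](C)(C)C(C)(C)C)c(C)c(C)c2O1
F11 | step 2 | 2-acetyl-3,5,6-trimethyl-1,4-phenylene diacetate | CC(=O)Oc1c(C)c(C)c(OC(C)=O)c(C(C)=O)c1C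
F12 | step 2 | 4-hydroxy-2,3,6-trimethyl-5-(3-oxobutanoyl)phenyl acetate | CC(=O)CC(=O)c1c(O)c(C)c(C)c(OC(C)=O)c1C
A1 | alternative 1 | methyl 2-[(2S)-6-methoxy-2,5,7,8-tetramethylchroman-2-yl]acetate | COC(=O)C[C@]1(C)CCc2c(C)c(OC)c(C)c(C)c2O1
A2 | alternative 1 | 4-methoxy-2,3,5-trimethyl-6-(3-methylbut-3-en-1-yl)phenol | C=C(C)CCc1c(C)c(OC)c(C)c(C)c1O
A3 | alternative 2 | 1,3-dioxoisoindolin-2-yl (4S)-7-[(2R)-6-acetoxy-2,5,7,8-tetramethylchroman-2-yl]-4-methylheptanoate | O=C(ON1C(=O)c2ccccc2C1=O)CC[C@@H](C)CCC[C@]1(C)CCc2c(C)c(OC(C)=O)c(C)c(C)c2O1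
A4 | alternative 2 | 1,3-dioxoisoindolin-2-yl (3R)-3,7-dimethyloct-7-enoate | C=C(C)CCC[C@@H](C)CC(=O)ON1C(=O)c2ccccc2C1=O
A5 | alternative 2 | (2R)-2,5,7,8-tetramethyl-2-[(4R,8S)-4,8,12-trimethyltridec-12-en-1-yl]chroman-6-yl acetate | C=C(C)CCC[C@@H](C)CCC[C@@H](C)CCC[C@]1(C)CCc2c(C)c(OC(C)=O)c(C)c(C)c2O1
A6 | alternative 3 | (2R)-2-[(3E,7E)-4,8-dimethyl-12-oxotrideca-3,7-dien-1-yl]-2,5,7,8-tetramethylchroman-6-yl acetate | CC(=O)CCC/C(C)=C/CC/C(C)=C/CC[C@]1(C)CCc2c(C)c(OC(C)=O)c(C)c(C)c2O1
A7 | alternative 3 | (2R)-2-[(4R,8S)-4,8-dimethyl-12-oxotridecyl]-2,5,7,8-tetramethylchroman-6-yl acetate | CC(=O)CCC[C@@H](C)CCC[C@@H](C)CCC[C@]1(C)CCc2c(C)c(OC(C)=O)c(C)c(C)c2O1
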